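## Analysis of the target

Sideritiflavone is a flavone: a benzo ring A fused to a 4-pyranone ring C (chromen-4-one), with a 3,4-dihydroxyphenyl ring B on C2. It has no stereocentre, so the problem is one of regiochemistry on oxygen. Ring A is fully substituted: C5 carries a hydroxyl that is hydrogen-bonded to the C4 carbonyl, C6, C7 and C8 each carry a methoxy group, and ring B keeps a free catechol. The sensitive parts are three. The catechol is easily oxidised and binds metals. Ring C can be opened at C2 by base or acid and reclosed through the other flanking oxygen (the Wessely–Moser pathway), which can exchange the C6 and C8 substituents. The tetra-oxygenated ring A is itself prone to oxidation. The difficulty is to place four oxygens on adjacent carbons of ring A in one defined pattern, three methylated and one free, while both hydroxyls of ring B end up free. The strategy rests on the fact that C6 and C8 are the two unsubstituted, nucleophilic carbons of a 5,7-dihydroxyflavone, each lying between two oxygen-bearing carbons, and that both need the same group, a methoxy group. With equal groups on C6 and C8, ring A is symmetric about the C4a–C7 axis, so opening and reclosure of ring C returns the same compound. The remaining choice between O5 and O7 is made by the hydrogen bond from the C5 hydroxyl to the C4 carbonyl.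

## Retrosynthetic reasoning

**12 ⇒ 11 (ketal C–O bonds on ring B).** The last bonds cut are the two O–C bonds joining the 3',4'-oxygens of ring B to a diphenylmethylene carbon, which leads from target 12 back to ketal 11. The free 3',4'-diol is the most fragile part of 12: it is oxidised easily, it binds copper, and its hydroxyls would compete in any O-methylation. It is therefore released last. The forward reaction must hydrolyse a diaryl ketal without touching three aryl methyl ethers or ring C, which mild aqueous acid should do.

**11 ⇒ 9 + 10 (O–CH3 bond at C7).** Cutting the C7 methyl gives diol 9 and iodomethane 10. This methyl is chosen, and not the one at C6 or C8, because its removal leaves a ring A in which C6 and C8 carry the same group. Precursor 9 is then symmetric about the C4a–C7 axis, and its two methoxy groups can come from one twofold reaction. The forward step must methylate O7 and spare O5. The structure provides for this: the C5 hydroxyl is held in a six-membered hydrogen bond to the C4 carbonyl, while the C7 hydroxyl is free and acidic.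

**9 ⇒ 6 + 7 (aryl C–O bonds at C6 and C8).** Both bonds are cut together, giving dibromide 6 and sodium methoxide 7. No bond of the carbon skeleton is broken. The cut is made here because C6 and C8 are the only ring A carbons that a 5,7-dioxygenated flavone leaves unsubstituted, and they are also the carbons at which an electrophilic halogen enters. The halide needed for a copper-mediated exchange can therefore be placed exactly where the oxygen is wanted. The forward reaction must exchange both bromides for methoxy groups in one operation, through the half-exchanged compound 8, without reductive loss of bromine. Ring opening at C2 is harmless because 6 and 9 are each symmetric in ring A, and at the stage of 8 it would only interchange two compounds that converge on 9.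

**6 ⇒ 3 + 4 (C–Br bonds at C6 and C8).** Removing both bromines gives ketal 3 and N-bromosuccinimide 4. The forward reaction is a twofold electrophilic substitution through monobromide 5. It must stay on ring A, which the two free hydroxyls of ring A should ensure, since ring B is present only as a diether.

**3 ⇒ 1 + 2 (ketal C–O bonds).** Opening the ketal gives luteolin 1 and dichlorodiphenylmethane 2. Compound 1 supplies the whole carbon skeleton, the C4 carbonyl, the C2–C3 double bond and six of the eight oxygens of 12. The protecting group must survive 4, hot sodium methoxide 7 and the base of the methylation, must leave with acid at the end, and must go on ring B only. A ketal bridging two neighbouring oxygens meets all three demands, because the C5 and C7 oxygens are not neighbours and cannot form such a ring.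

## Alternatives that were turned down

**Alternative 1:** Dötz benzannulation of ring A onto a saturated ring C.
- **Disconnection:** ring A is cut into C8 (a carbene carbon), C7 and C6 (an alkyne) and C5 (a carbonyl ligand). The bonds C8–C7, C6–C5 and C5–C4a are made in one step on a 2-aryl-dihydropyran that already holds O1, C2, C3, C4, C4a and C8a.
- **Forward key step:** the alkenyl(methoxy)carbene complex A2, whose Cr(CO)5 carbene unit sits on the enol-ether carbon C8a, is heated with dimethoxyethyne A3. Alkyne insertion, CO insertion and electrocyclic closure of the dienylketene onto C4a should give, after removal of the metal, the racemic flavan A1.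
- **For:** the mechanism dictates the oxygen pattern. The carbene methoxy ends at C8, the alkyne brings the C6 and C7 methoxy groups, and the inserted CO becomes the one free hydroxyl at C5. A symmetric alkyne removes any regiochemical question. On this point the alternative is stronger than the chosen route, which must tell O7 from O5 in step 4. The chosen route offers instead a differentiation that costs one step and rests on a hydrogen bond that is always present.
- **Against:**
  - A3 is a thermally fragile bis-donor alkyne, while the benzannulation needs heat, and heteroatom-substituted alkynes tend to leave the phenol-forming pathway (insertion without CO uptake, four- and five-membered ring products).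
  - A full equivalent of zerovalent chromium is consumed.
  - A2 must be made by α-lithiation of an enol ether in the presence of two benzyl ethers.
  - The heaviest objection lies in A1 itself: it is a flavan, with a methylene at C4 and a saturated C2–C3 bond. A benzylic oxidation at C4 and a dehydrogenation must follow, on a ring A whose C5 hydroxyl is para to the C8 methoxy group and is thus prone to over-oxidation to the quinone level. A second benzylic position at C2 and two benzyl ethers compete, and the C2 stereocentre is made only to be destroyed.
- **Comparison:** the chosen route starts with the C4 carbonyl and the C2–C3 double bond in place and replaces two C–H bonds in five steps. This alternative would need more than twice as many steps, and its hardest steps come after its key step.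

**Alternative 2:** Squarate ring expansion (Moore rearrangement) onto a 4-pyranone.
- **Disconnection:** C5, C6, C7 and C8 come from dimethyl squarate A6. C4a–C5 is made by adding a C5-metallated 2-aryl-4-pyranone to one carbonyl of A6, and the key step forms C8–C8a.
- **Forward key step:** on heating, hydroxycyclobutenone A5 opens by conrotatory 4π ring opening, with the hydroxyl turning outward, to a dienylketene. The ketene carbon closes by 6π electrocyclisation onto the free C–H carbon of the pyranone (C8a), and tautomerisation should give hydroquinone A4.
- **For:** the plan is convergent, and A6 delivers the C6 and C7 methoxy groups. Ring C and the C4 carbonyl are present at the right oxidation level, and connectivity fixes the ring fusion. No halogen and no copper exchange on an electron-rich ring are needed. On that point it is stronger than the chosen route, whose key step must outrun hydrodebromination; the chosen route answers with a starting material that already holds the whole skeleton. The end game would also be short and would use the same chelation logic: in A4 the C8 hydroxyl is free and the C5 hydroxyl is hydrogen-bonded, so one methylation and a debenzylation would give 12.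
- **Against:**
  - The nucleophile is a 4-pyranone carrying a carbon–metal bond next to its own carbonyl. 4-Pyranones are vinylogous esters that accept nucleophiles at the carbons next to the ring oxygen, and the halogenated pyranone needed for metalation must itself be made in several steps.
  - In the dienylketene, rotation about the C4a–C5 bond decides whether the ketene meets the C8a–H carbon or the C4 carbonyl oxygen. Closure on oxygen, or capture of the ketene by the tertiary hydroxyl, competes with the electrocyclisation onto an electron-poor pyranone carbon.
  - A4 is a 5,8-hydroquinone and would be oxidised by air.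
- **Comparison:** counting pyranone synthesis, halogenation, addition, thermolysis, methylation and debenzylation, the route would run to at least eight steps against five.

**Alternative 3:** Biomimetic folding of a masked polyketide.
- **Disconnection:** C4a–C8a (ring A, Claisen condensation) and O1–C2 (ring C, cyclodehydration). Rings A and C come from one linear aroyl tetraketide ester whose C6 and C8 carry methoxy groups, stored as the 4-pyranone A8 (C4, C4a, C5, C6 and C7 lie in the pyranone ring).
- **Forward key step:** magnesium methoxide A9 in its parent alcohol opens the pyranone of A8 to a magnesium-chelated polycarbonyl chain. The carbanion at C4a, between the C4 and C5 carbonyls, attacks the terminal ester carbon C8a and closes ring A as an acylated triol. On acidification a phenol oxygen adds to the C2 ketone and loses water to close ring C, giving A7.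
- **For:** it follows the biosynthetic logic, and chain construction places every oxygen of ring A. It needs no halogenation, no metal-mediated coupling and no natural flavone, and it opens access to analogues with other groups on C6 and C8. On these points it is stronger than the chosen route. The ring C closure is degenerate for the same symmetry reason as in the chosen route.
- **Against:**
  - A7 has the ring A pattern of compound 9 and differs only in the ring B protecting groups. The alternative thus arrives where the chosen route stands after three steps, and the same O7 methylation and deprotection still follow.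
  - The chain of A8 with its two α-methoxy groups must be assembled stepwise.
  - α-Alkoxy groups slow enolisation and leave other folding modes open: aldol closure of C3 onto the C7 carbonyl or of C8 onto the C4 carbonyl, and reclosure to a pyranone or pyrone. Only the magnesium template selects among them.
- **Comparison:** the chosen route takes from 1 what this alternative must build, and spends its one risky step on two C–O bonds instead of on a folding selectivity.

Key step: step 3

Remark on the chemistry: the order in which C6 and C8 react in steps 2 and 3 is not fixed by the route; the first event is written at C8 (compounds 5 and 8), and the opposite order would lead to the same dibromide 6 and the same dimethoxy compound 9.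

## Route

Step 1
Reactants: 1 luteolin, 2-(3,4-dihydroxyphenyl)-5,7-dihydroxychromen-4-one; 2 dichlorodiphenylmethane
Product: 3 5,7-dihydroxy-2-(2,2-diphenyl-1,3-benzodioxol-5-yl)chromen-4-one (luteolin 3',4'-diphenylmethylene ketal)
Conditions: Ph2CCl2 (1.5 equiv), Ph2O, 175 °C, 30 min, N2
Reagents that add atoms: dichlorodiphenylmethane, ClC(Cl)(c1ccccc1)c1ccccc1
Why: Thermal ketalisation of a catechol with a geminal dichloride: Ph2CCl2 ionises to the chlorodiphenylmethyl cation, one ring B oxygen attacks, and the neighbouring oxygen closes the five-membered 1,3-dioxole with loss of the second HCl. Only the 3',4'-pair can form such a ring, so the C5 and C7 hydroxyls stay free, and any open ether formed at O7 is labile and is lost on work-up. This is the established catechol-selective protection of polyhydroxyflavones.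

Step 2
Reactants: 3 5,7-dihydroxy-2-(2,2-diphenyl-1,3-benzodioxol-5-yl)chromen-4-one; 4 N-bromosuccinimide
Product: 6 6,8-dibromo-5,7-dihydroxy-2-(2,2-diphenyl-1,3-benzodioxol-5-yl)chromen-4-one, via C8 monobromide 5 (not isolated)
Conditions: NBS (2.05 equiv), DMF, 0 °C to rt, dark
Reagents that add atoms: N-bromosuccinimide, O=C1CCC(=O)N1Br
Why: Electrophilic aromatic bromination: C6 and C8 are each ortho or para to both free hydroxyls and to O1, so ring A is far more nucleophilic than ring B (a diether conjugated to the electron-poor pyranone) or C3. Two equivalents of NBS at low temperature should therefore stop at the 6,8-dibromide, through monobromide 5, and the ketal is inert to NBS.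

Step 3
Reactants: 6 6,8-dibromo-5,7-dihydroxy-2-(2,2-diphenyl-1,3-benzodioxol-5-yl)chromen-4-one; 7 sodium methoxide
Product: 9 5,7-dihydroxy-6,8-dimethoxy-2-(2,2-diphenyl-1,3-benzodioxol-5-yl)chromen-4-one, via 6-bromo-8-methoxy intermediate 8 (not isolated)
Conditions: NaOMe (12 equiv, 25% in MeOH), CuBr (0.3 equiv), dry DMF, 110 °C, argon; then cold dilute HCl
Reagents that add atoms: sodium methoxide, [Na+].[O-]C
Why: This is an Ullmann-type copper-mediated exchange of aryl bromide for methoxide, the known way to turn 6,8-dihalo-5,7-dihydroxyflavones into their 6,8-dimethoxy counterparts. Excess NaOMe first deprotonates both phenols and converts CuBr into a methoxide complex of monovalent copper; this inserts into a C–Br bond of ring A to give an aryl species of trivalent copper, and reductive elimination forms the C–OMe bond and returns monovalent copper. The sequence runs twice, through the bromo methoxy compound 8, so the C6–O and C8–O bonds are both made in one operation. The phenoxide oxygens next to each bromine (O5 and O7 at C6, O7 at C8) can hold the copper close to the halide, which offsets the low electrophilicity of the electron-rich ring. No ring is closed and no stereocentre is created. The selectivity needed is exchange over hydrodebromination and ring A over ring B: the only halogens sit on ring A because step 2 placed them there, and dry DMF with a large excess of methoxide keeps proton sources low and the copper methoxide concentration high. Methoxide can add to C2 and open ring C, but in 6 and in 9 the groups on C6 and C8 are identical, so reclosure through either phenoxide returns the same flavone, and at the stage of 8 such an event would only interchange bromine and methoxy, both isomers leading on to 9. The ketal on ring B is inert to base.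

Step 4
Reactants: 9 5,7-dihydroxy-6,8-dimethoxy-2-(2,2-diphenyl-1,3-benzodioxol-5-yl)chromen-4-one; 10 iodomethane
Product: 11 5-hydroxy-6,7,8-trimethoxy-2-(2,2-diphenyl-1,3-benzodioxol-5-yl)chromen-4-one
Conditions: MeI (1.1 equiv), K2CO3 (1.2 equiv), acetone, rt to 40 °C
Reagents that add atoms: iodomethane, CI
Why: Williamson ether synthesis under acidity control: the C7 hydroxyl is para to the carbonyl-bearing C4a, is not hydrogen-bonded and is deprotonated by K2CO3, whereas the C5 hydroxyl is locked in a hydrogen bond to the C4 carbonyl and is both less acidic and less nucleophilic. With about one equivalent of the small electrophile MeI only O7 should be methylated, and ring B has no free hydroxyl.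

Step 5
Reactants: 11 5-hydroxy-6,7,8-trimethoxy-2-(2,2-diphenyl-1,3-benzodioxol-5-yl)chromen-4-one
Product: 12 sideritiflavone, 2-(3,4-dihydroxyphenyl)-5-hydroxy-6,7,8-trimethoxychromen-4-one
Conditions: AcOH/H2O (4:1), reflux, argon
Reagents that add atoms: none
Why: Acid-catalysed ketal hydrolysis: protonation of a ketal oxygen, ionisation to the diphenyl-stabilised oxocarbenium ion, capture by water and collapse release the catechol and benzophenone. Aryl methyl ethers, the chelated phenol and the pyranone are stable to hot aqueous acetic acid, and any acid-induced opening and reclosure of ring C is degenerate because C6 and C8 both carry methoxy groups. Inert gas protects the liberated catechol.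

## Compound list

1 | luteolin, 2-(3,4-dihydroxyphenyl)-5,7-dihydroxychromen-4-one | O=c1cc(-c2ccc(O)c(O)c2)oc2cc(O)cc(O)c12 | starting material
2 | dichlorodiphenylmethane | ClC(Cl)(c1ccccc1)c1ccccc1 | starting material
3 | 5,7-dihydroxy-2-(2,2-diphenyl-1,3-benzodioxol-5-yl)chromen-4-one | O=c1cc(-c2ccc3c(c2)OC(c2ccccc2)(c2ccccc2)O3)oc2cc(O)cc(O)c12 | intermediate
4 | N-bromosuccinimide | O=C1CCC(=O)N1Br | starting material
5 | 8-bromo-5,7-dihydroxy-2-(2,2-diphenyl-1,3-benzodioxol-5-yl)chromen-4-one | O=c1cc(-c2ccc3c(c2)OC(c2ccccc2)(c2ccccc2)O3)oc2c(Br)c(O)cc(O)c12 | intermediate
6 | 6,8-dibromo-5,7-dihydroxy-2-(2,2-diphenyl-1,3-benzodioxol-5-yl)chromen-4-one | O=c1cc(-c2ccc3c(c2)OC(c2ccccc2)(c2ccccc2)O3)oc2c(Br)c(O)c(Br)c(O)c12 | intermediate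
7 | sodium methoxide | [Na+].[O-]C | starting material
8 | 6-bromo-5,7-dihydroxy-8-methoxy-2-(2,2-diphenyl-1,3-benzodioxol-5-yl)chromen-4-one | O=c1cc(-c2ccc3c(c2)OC(c2ccccc2)(c2ccccc2)O3)oc2c(OC)c(O)c(Br)c(O)c12 | intermediate
9 | 5,7-dihydroxy-6,8-dimethoxy-2-(2,2-diphenyl-1,3-benzodioxol-5-yl)chromen-4-one | COc1c(O)c(OC)c2oc(-c3ccc4c(c3)OC(c3ccccc3)(c3ccccc3)O4)cc(=O)c2c1O | intermediate
10 | iodomethane | CI | starting material
11 | 5-hydroxy-6,7,8-trimethoxy-2-(2,2-diphenyl-1,3-benzodioxol-5-yl)chromen-4-one | COc1c(OC)c(OC)c2oc(-c3ccc4c(c3)OC(c3ccccc3)(c3ccccc3)O4)cc(=O)c2c1O | intermediate
12 | sideritiflavone, 2-(3,4-dihydroxyphenyl)-5-hydroxy-6,7,8-trimethoxychromen-4-one | COc1c(OC)c(O)c2c(=O)cc(-c3ccc(O)c(O)c3)oc2c1OC | target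

## Step count and risks

Total step count: 5. Longest linear sequence: 5 steps (1 → 3 → 6 → 9 → 11 → 12).

**Step 3 (key step).**
- **What may go wrong:** reductive loss of bromine in place of C–O bond formation (protonation or hydride transfer at the aryl copper stage), or stalling after the first exchange. Both are favoured because the ring reacts as a doubly deprotonated, very electron-rich bis-phenoxide.
- **Fallback, from 6, returning at 12:** both phenols of 6 are methylated first (excess MeI, K2CO3, DMF, 60 °C; the chelated C5 hydroxyl needs the forcing conditions) to give 6,8-dibromo-5,7-dimethoxy-2-(2,2-diphenyl-1,3-benzodioxol-5-yl)chromen-4-one F1. The copper/methoxide exchange (NaOMe, CuBr, DMF, 110 °C) is then run on this neutral ring, the substrate class on which it is most reliable, to give 5,6,7,8-tetramethoxy-2-(2,2-diphenyl-1,3-benzodioxol-5-yl)chromen-4-one F2. Hot aqueous acetic acid removes the ketal to give 2-(3,4-dihydroxyphenyl)-5,6,7,8-tetramethoxychromen-4-one F3. BCl3 in CH2Cl2 at −78 to 0 °C then cleaves only the C5 methyl ether, the one that can form a six-membered boron chelate with the C4 carbonyl, and returns the route to target 12.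
- **What changes:** the coupling no longer has to work on a phenoxide, and the C5 hydroxyl is freed at the end by chelation-directed demethylation instead of being spared in step 4.

**Step 4.**
- **What may go wrong:** over-methylation at O5, or incomplete methylation. The C7 hydroxyl of 9 lies between two methoxy groups, which shield it and, as donors, lower its acidity, so the reactivity gap to the chelated C5 hydroxyl is narrower than in a plain 5,7-dihydroxyflavone.
- **Fallback, from 6, returning at 11:** the choice between O7 and O5 is made one stage earlier, on dibromide 6, where the C7 hydroxyl is flanked by two bromine atoms and is by far the more acidic. One equivalent of MeI with K2CO3 in acetone should give 6,8-dibromo-5-hydroxy-7-methoxy-2-(2,2-diphenyl-1,3-benzodioxol-5-yl)chromen-4-one F4. The copper/methoxide exchange of step 3 on F4, now a mono-phenoxide, leads directly to 11, so compound 9 and step 4 are bypassed. Ring opening and reclosure stay degenerate, because C6 and C8 carry equal groups at the start and at the end.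

**Step 2.**
- **What may go wrong:** bromination not stopping cleanly on ring A (attack at C3 or on ring B with a slight excess of NBS, or oxidation of the electron-rich bis-phenol), or incomplete second bromination with too little reagent.
- **Fallback, from 3, returning at 9:** iodine with NaHCO3 in aqueous THF at 0 °C iodinates only a ring that is present as a phenoxide, which excludes ring B and C3. It should give 5,7-dihydroxy-6,8-diiodo-2-(2,2-diphenyl-1,3-benzodioxol-5-yl)chromen-4-one F5. The diiodide then takes the place of 6 in the copper/methoxide exchange, where C–I bonds react with copper more readily, and gives 9.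

**Step 1.**
- **What may go wrong:** O-alkylation at the acidic C7 hydroxyl with oligomer formation at 175 °C, incomplete conversion of the poorly soluble luteolin, and losses on separation from the high-boiling solvent.
- **Fallback, from 2, returning at 3:** the ketal is made on a small catechol, and rings A and C are then built around it. Methyl 3,4-dihydroxybenzoate and 2 (neat, 170 °C) give methyl 2,2-diphenyl-1,3-benzodioxole-5-carboxylate F6. Claisen condensation with the lithium enolate of ethyl acetate (LiN(SiMe3)2, THF, −78 °C to rt) gives ethyl 3-(2,2-diphenyl-1,3-benzodioxol-5-yl)-3-oxopropanoate F7. Thermal condensation of F7 with phloroglucinol (neat, 240 °C, Mentzer pyrone synthesis) closes ring C onto the symmetric triol and gives 3. This gives up the natural flavone as the source of the skeleton but leaves the key step unchanged.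

## Further compounds

F1 | step 3 | 6,8-dibromo-5,7-dimethoxy-2-(2,2-diphenyl-1,3-benzodioxol-5-yl)chromen-4-one | COc1c(Br)c(OC)c2c(=O)cc(-c3ccc4c(c3)OC(c3ccccc3)(c3ccccc3)O4)oc2c1Br
F2 | step 3 | 5,6,7,8-tetramethoxy-2-(2,2-diphenyl-1,3-benzodioxol-5-yl)chromen-4-one | COc1c(OC)c(OC)c2c(=O)cc(-c3ccc4c(c3)OC(c3ccccc3)(c3ccccc3)O4)oc2c1OC
F3 | step 3 | 2-(3,4-dihydroxyphenyl)-5,6,7,8-tetramethoxychromen-4-one | COc1c(OC)c(OC)c2c(=O)cc(-c3ccc(O)c(O)c3)oc2c1OC
F4 | step 4 | 6,8-dibromo-5-hydroxy-7-methoxy-2-(2,2-diphenyl-1,3-benzodioxol-5-yl)chromen-4-one | COc1c(Br)c(O)c2c(=O)cc(-c3ccc4c(c3)OC(c3ccccc3)(c3ccccc3)O4)oc2c1Br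
F5 | step 2 | 5,7-dihydroxy-6,8-diiodo-2-(2,2-diphenyl-1,3-benzodioxol-5-yl)chromen-4-one | O=c1cc(-c2ccc3c(c2)OC(c2ccccc2)(c2ccccc2)O3)oc2c(I)c(O)c(I)c(O)c12
F6 | step 1 | methyl 2,2-diphenyl-1,3-benzodioxole-5-carboxylate | COC(=O)c1ccc2c(c1)OC(c1ccccc1)(c1ccccc1)O2
F7 | step 1 | ethyl 3-(2,2-diphenyl-1,3-benzodioxol-5-yl)-3-oxopropanoate | CCOC(=O)CC(=O)c1ccc2c(c1)OC(c1ccccc1)(c1ccccc1)O2
A1 | alternative 1 | 2-[3,4-bis(benzyloxy)phenyl]-6,7,8-trimethoxy-3,4-dihydro-2H-chromen-5-ol (racemic flavan) | COc1c(OC)c(OC)c(O)c2c1OC(c1ccc(OCc3ccccc3)c(OCc3ccccc3)c1)CC2
A2 | alternative 1 | pentacarbonyl{[2-(3,4-bis(benzyloxy)phenyl)-3,4-dihydro-2H-pyran-6-yl](methoxy)methylidene}chromium (racemic) | COC(=[Cr](=C=O)(=C=O)(=C=O)(=C=O)=C=O)C1=CCCC(c2ccc(OCc3ccccc3)c(OCc3ccccc3)c2)O1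
A3 | alternative 1 | dimethoxyethyne | COC#COC
A4 | alternative 2 | 2-[3,4-bis(benzyloxy)phenyl]-5,8-dihydroxy-6,7-dimethoxychromen-4-one | COc1c(OC)c(O)c2c(=O)cc(-c3ccc(OCc4ccccc4)c(OCc4ccccc4)c3)oc2c1O
A5 | alternative 2 | 2-[3,4-bis(benzyloxy)phenyl]-5-(1-hydroxy-2,3-dimethoxy-4-oxocyclobut-2-en-1-yl)pyran-4-one (racemic) | COC1=C(OC)C(O)(c2coc(-c3ccc(OCc4ccccc4)c(OCc4ccccc4)c3)cc2=O)C1=O
A6 | alternative 2 | dimethyl squarate, 3,4-dimethoxycyclobut-3-ene-1,2-dione | COC1=C(OC)C(=O)C1=O
A7 | alternative 3 | 2-[3,4-bis(benzyloxy)phenyl]-5,7-dihydroxy-6,8-dimethoxychromen-4-one | COc1c(O)c(OC)c2oc(-c3ccc(OCc4ccccc4)c(OCc4ccccc4)c3)cc(=O)c2c1O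
A8 | alternative 3 | methyl 2-{6-[2-(3,4-bis(benzyloxy)phenyl)-2-oxoethyl]-3-methoxy-4-oxo-4H-pyran-2-yl}-2-methoxyacetate (racemic) | COC(=O)C(OC)c1oc(CC(=O)c2ccc(OCc3ccccc3)c(OCc3ccccc3)c2)cc(=O)c1OC
A9 | alternative 3 | magnesium methoxide | [Mg+2].[O-]C.[O-]C
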